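**Retrosynthetic overview**
1. Target 15 ⇐ enone 12 by (S)-CBS reduction in the last step, which sets the single (R) carbinol centre.
2. 12 ⇐ C8‑CH2–C(=O) bond: A‑ring o‑quinone methide 10 (electrophilic CH2) + methacryloyl anion equivalent (thiazolium Breslow intermediate 11 of methacrolein 9), joining two natively electrophilic carbons.
3. 10 ⇐ C‑8 Mannich base 8 ⇐ luteone 7 ⇐ C‑6 nuclear prenylation of 2'-hydroxygenistein 5.
4. 5 ⇐ O‑demethylation of isoflavone 4 ⇐ one‑pot acylation/C1 ring closure of phloroglucinol 1 + 2,4‑dimethoxyphenylacetic acid 2.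
5. Ring order: A and B rings are bought; the pyranone C ring is the only ring formed (step 1).

Assumption: the [C@H] centre is read as (R) (OH > isopropenyl > CH2Ar > H), and the C‑6/C‑8 assignments of 7 and 8 are confirmed by HMBC from the chelated 5‑OH.

**Step 1**
Reactants: 1 phloroglucinol; 2 2,4-dimethoxyphenylacetic acid
Product: 4 5,7-dihydroxy-3-(2,4-dimethoxyphenyl)-4H-chromen-4-one, via deoxybenzoin 3 (not isolated)
Conditions: BF3·OEt2 (solvent), 85 °C, 1.5 h; then DMF, MsCl (3 equiv), 50→75 °C, 2 h; aq. NaOAc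
Reagents that add atoms: N,N-dimethylformamide, CN(C)C=O (supplies C‑2)
Why: Friedel–Crafts C‑acylation of symmetric phloroglucinol gives the deoxybenzoin as its BF2 chelate, whose methylene is formylated by the DMF/MsCl Vilsmeier‑type reagent and closes onto an ortho OH (one‑pot deoxybenzoin isoflavone synthesis); no regiochemical or stereochemical issue.

**Step 2**
Reactants: 4 5,7-dihydroxy-3-(2,4-dimethoxyphenyl)-4H-chromen-4-one
Product: 5 5,7-dihydroxy-3-(2,4-dihydroxyphenyl)-4H-chromen-4-one (2'-hydroxygenistein)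
Conditions: BBr3 (6 equiv), CH2Cl2, −78 °C→rt, 16 h; then ice/MeOH
Reagents that add atoms: none
Why: BBr3 aryl methyl ether cleavage (bromide attacks the O‑methyl of the ArO(Me)–BBr2 adduct) frees both B‑ring phenols before any acid‑sensitive alkene is present; the chromone and the chelated 5‑OH are inert.

**Step 3**
Reactants: 5 2'-hydroxygenistein; 6 prenyl bromide
Product: 7 5,7-dihydroxy-3-(2,4-dihydroxyphenyl)-6-(3-methylbut-2-en-1-yl)-4H-chromen-4-one (luteone)
Conditions: NaOMe (1.1 equiv), MeOH, 0 °C; 6 (1.5 equiv), 0 °C→rt, 12 h; chromatography (recover 5)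
Reagents that add atoms: none
Why: Nuclear prenylation, i.e. C‑alkylation of the ambident 7‑phenoxide (a vinylogous carboxylate) in a protic solvent that hydrogen‑bonds the oxygen; C‑6, flanked by the chelated 5‑OH and 7‑O−, is the preferred carbon, and with 1.1 equiv of base the less acidic B‑ring phenols stay protonated; no stereocentre.

**Step 4**
Reactants: 7 luteone
Product: 8 8-[(dimethylamino)methyl]-5,7-dihydroxy-3-(2,4-dihydroxyphenyl)-6-(3-methylbut-2-en-1-yl)-4H-chromen-4-one
Conditions: (Me2N)2CH2 (1.1 equiv), 1,4-dioxane, 70 °C, 3 h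
Reagents that add atoms: bis(dimethylamino)methane, CN(C)CN(C)C
Why: Phenolic Mannich reaction in which the acidic 7‑OH (pKa about 7) protonates the aminal and the resulting iminium/7‑phenoxide ion pair collapses at C‑8, the only free A‑ring carbon; the B‑ring phenols are too weakly acidic to ionise the aminal with one equivalent at 70 °C; no stereocentre.

**Step 5**
Reactants: 8 C‑8 Mannich base of luteone; 9 methacrolein
Product: 12 3-(2,4-dihydroxyphenyl)-5,7-dihydroxy-8-(3-methyl-2-oxobut-3-en-1-yl)-6-(3-methylbut-2-en-1-yl)-4H-chromen-4-one, via o-quinone methide 10 (not isolated), via Breslow intermediate 11 (not isolated)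
Conditions: 9 (5 equiv), 3-benzyl-5-(2-hydroxyethyl)-4-methylthiazolium chloride (30 mol %), Et3N (60 mol %), BHT (cat.), 1,4-dioxane, 100 °C, sealed tube, Ar, 12 h
Reagents that add atoms: none
Why: Proposed new method: on heating, the zwitterionic phenolic Mannich base loses Me2NH (E1cB retro‑Mannich, known for 7‑hydroxy‑8‑aminomethylisoflavones) to give o‑quinone methide 10, whose exocyclic CH2 is a strong Michael‑type electrophile, while the thiazol‑2‑ylidene turns methacrolein into Breslow intermediate 11, an acyl anion equivalent that adds through its former carbonyl carbon to that CH2 (driven by re‑aromatisation) and then expels the carbene to give ketone 12; the closest known chemistry is the Stetter reaction and the thiazolium/NHC‑mediated acyl‑anion addition to quinone methides, a thiazolium carbene being chosen because it steers enals to acyl‑anion and not homoenolate reactivity; C‑6 is blocked by prenyl so no free A‑ring carbon can attack the o‑QM, excess methacrolein scavenges the liberated amine, and no stereocentre is formed.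

**Step 6**
Reactants: 12 C‑8 enone
Product: 15 3-(2,4-dihydroxyphenyl)-5,7-dihydroxy-8-[(2R)-2-hydroxy-3-methylbut-3-en-1-yl]-6-(3-methylbut-2-en-1-yl)-4H-chromen-4-one, via tetra-TMS ketone 13 (not isolated), via tetra-TMS alcohol 14 (not isolated)
Conditions: HMDS (6 equiv), TMSCl (cat.), THF, 50 °C, then evaporate; (S)-Me-CBS (20 mol %), catecholborane (2 equiv), toluene, −78 °C, 12 h; MeOH, then aq. citric acid, 0 °C→rt
Reagents that add atoms: none
Why: Transient per‑O‑silylation masks the acidic phenols and the 5‑OH/C‑4 chelate and makes the substrate toluene‑soluble, after which Corey–Bakshi–Shibata reduction delivers hydride to the enone carbonyl with isopropenyl as the large and CH2Ar as the small group, so the (S)‑catalyst gives the (R)‑allylic alcohol (same sense as acetophenone to (R)-1-phenylethanol, CIP order OH > isopropenyl > CH2Ar); catecholborane at −78 °C neither hydroborates the alkenes nor reduces the chromone, and mild acidic methanolysis removes the TMS groups.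

**Compound list**
1 | phloroglucinol (benzene-1,3,5-triol) | Oc1cc(O)cc(O)c1 | starting material
2 | 2,4-dimethoxyphenylacetic acid | COc1ccc(CC(=O)O)c(OC)c1 | starting material
3 | 2-(2,4-dimethoxyphenyl)-1-(2,4,6-trihydroxyphenyl)ethan-1-one (deoxybenzoin; BF2 chelate in the flask) | COc1ccc(CC(=O)c2c(O)cc(O)cc2O)c(OC)c1 | intermediate
4 | 5,7-dihydroxy-3-(2,4-dimethoxyphenyl)-4H-chromen-4-one | COc1ccc(-c2coc3cc(O)cc(O)c3c2=O)c(OC)c1 | intermediate
5 | 5,7-dihydroxy-3-(2,4-dihydroxyphenyl)-4H-chromen-4-one (2'-hydroxygenistein) | Oc1ccc(-c2coc3cc(O)cc(O)c3c2=O)c(O)c1 | intermediate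
6 | prenyl bromide (1-bromo-3-methylbut-2-ene) | CC(C)=CCBr | starting material
7 | 5,7-dihydroxy-3-(2,4-dihydroxyphenyl)-6-(3-methylbut-2-en-1-yl)-4H-chromen-4-one (luteone) | CC(C)=CCc1c(O)cc2occ(-c3ccc(O)cc3O)c(=O)c2c1O | intermediate
8 | 8-[(dimethylamino)methyl]-5,7-dihydroxy-3-(2,4-dihydroxyphenyl)-6-(3-methylbut-2-en-1-yl)-4H-chromen-4-one | CN(C)Cc1c(O)c(CC=C(C)C)c(O)c2c(=O)c(-c3ccc(O)cc3O)coc12 | intermediate
9 | methacrolein (2-methylprop-2-enal) | C=C(C)C=O | starting material
10 | 3-(2,4-dihydroxyphenyl)-5-hydroxy-8-methylidene-6-(3-methylbut-2-en-1-yl)-8H-chromene-4,7-dione (A‑ring o‑quinone methide) | C=C1C(=O)C(CC=C(C)C)=C(O)C2=C1OC=C(c3ccc(O)cc3O)C2=O | intermediate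
11 | 1-[3-benzyl-5-(2-hydroxyethyl)-4-methyl-1,3-thiazol-2(3H)-ylidene]-2-methylprop-2-en-1-ol (Breslow intermediate of 9, catalyst‑bound) | C=C(C)C(O)=C1SC(CCO)=C(C)N1Cc2ccccc2 | intermediate
12 | 3-(2,4-dihydroxyphenyl)-5,7-dihydroxy-8-(3-methyl-2-oxobut-3-en-1-yl)-6-(3-methylbut-2-en-1-yl)-4H-chromen-4-one | C=C(C)C(=O)Cc1c(O)c(CC=C(C)C)c(O)c2c(=O)c(-c3ccc(O)cc3O)coc12 | intermediate
13 | 3-[2,4-bis(trimethylsilyloxy)phenyl]-8-(3-methyl-2-oxobut-3-en-1-yl)-6-(3-methylbut-2-en-1-yl)-5,7-bis(trimethylsilyloxy)-4H-chromen-4-one | C=C(C)C(=O)Cc1c(O[Si](C)(C)C)c(CC=C(C)C)c(O[Si](C)(C)C)c2c(=O)c(-c3ccc(O[Si](C)(C)C)cc3O[Si](C)(C)C)coc12 | intermediate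
14 | 3-[2,4-bis(trimethylsilyloxy)phenyl]-8-[(2R)-2-hydroxy-3-methylbut-3-en-1-yl]-6-(3-methylbut-2-en-1-yl)-5,7-bis(trimethylsilyloxy)-4H-chromen-4-one | C=C(C)[C@H](O)Cc1c(O[Si](C)(C)C)c(CC=C(C)C)c(O[Si](C)(C)C)c2c(=O)c(-c3ccc(O[Si](C)(C)C)cc3O[Si](C)(C)C)coc12 | intermediate
15 | 3-(2,4-dihydroxyphenyl)-5,7-dihydroxy-8-[(2R)-2-hydroxy-3-methylbut-3-en-1-yl]-6-(3-methylbut-2-en-1-yl)-4H-chromen-4-one | C=C(C)[C@H](O)Cc1c(O)c(CC=C(C)C)c(O)c2c(=O)c(-c3ccc(O)cc3O)coc12 | target

**Totals**
Total step count: 6. Longest linear sequence: 6 (fully linear).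

**Three steps most likely to fail**

Step 5 (key coupling). The free phenols may be acylated by the enal‑derived acyl azolium (redox esterification). Methacrolein may self‑condense, or the enone product may serve as a second Stetter acceptor or add dimethylamine. The Mannich base may also need more heat than the carbene tolerates. The fallback sets out from 8 and comes back at 12. It uses a nitronate as the masked acyl anion. Compound 8 is heated with 2-methyl-3-nitroprop-1-ene (3 equiv) in dioxane at 90–100 °C; the nitronate, formed by the liberated amine, adds through its α‑carbon to o‑quinone methide 10 to give the racemic 8-(3-methyl-2-nitrobut-3-en-1-yl)luteone F1. A reductive Nef reaction (NaOMe, then buffered aqueous TiCl3/NH4OAc) converts it into ketone 12.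

Step 3 (C‑6 prenylation). Expect about 25–35 % of 7 beside 7‑O‑prenyl, 8‑C‑prenyl and 6,8‑diprenyl products; the 6/8 ratio is the weak point. The fallback sets out from 4 and comes back at 15; it fixes the regiochemistry with the Mannich reaction and adds the prenyl group last.
- Compound 4 is aminomethylated with bis(dimethylamino)methane, which on a 5,7‑dihydroxyisoflavone with a methylated B ring goes to C‑8, to give 8-[(dimethylamino)methyl]-5,7-dihydroxy-3-(2,4-dimethoxyphenyl)chromen-4-one F2.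
- BBr3 gives the demethylated Mannich base F3.
- The thiazolium/methacrolein coupling of step 5 runs through the 6‑unsubstituted o‑quinone methide F4 to the des‑prenyl enone F5.
- Silylation, (S)-CBS reduction and desilylation as in step 6 run through the des‑prenyl tetra‑TMS ketone F6 and the des‑prenyl tetra‑TMS alcohol F7 to the des‑prenyl (R)‑alcohol F8.
- Finally, C‑prenylation with 6 (NaOMe, MeOH) at C‑6, now the only free A‑ring carbon, gives 15.

Step 6 (CBS reduction). Silylation of the chelated 5‑OH may be incomplete, and the bulky CH2Ar group may lower facial discrimination; the ee must be checked by chiral HPLC or Mosher ester. The fallback sets out from 12 and comes back at 15. Luche reduction (NaBH4, CeCl3·7H2O, MeOH, −40 °C) gives the racemic allylic alcohol F9. Lipase‑catalysed kinetic resolution (Burkholderia cepacia lipase, vinyl acetate, MTBE, 30 °C) acylates the (S)‑enantiomer (Kazlauskas rule with CH2Ar as the large group) to the (S)‑acetate F10, which is separated by chromatography. The unreacted (R)‑alcohol is 15.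

**Further compounds**
F1 | step 5 | 3-(2,4-dihydroxyphenyl)-5,7-dihydroxy-8-(3-methyl-2-nitrobut-3-en-1-yl)-6-(3-methylbut-2-en-1-yl)-4H-chromen-4-one (racemic) | C=C(C)C(Cc1c(O)c(CC=C(C)C)c(O)c2c(=O)c(-c3ccc(O)cc3O)coc12)[N+](=O)[O-]
F2 | step 3 | 8-[(dimethylamino)methyl]-5,7-dihydroxy-3-(2,4-dimethoxyphenyl)-4H-chromen-4-one | CN(C)Cc1c(O)cc(O)c2c(=O)c(-c3ccc(OC)cc3OC)coc12
F3 | step 3 | 8-[(dimethylamino)methyl]-5,7-dihydroxy-3-(2,4-dihydroxyphenyl)-4H-chromen-4-one (demethylated Mannich base) | CN(C)Cc1c(O)cc(O)c2c(=O)c(-c3ccc(O)cc3O)coc12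
F4 | step 3 | 3-(2,4-dihydroxyphenyl)-5-hydroxy-8-methylidene-8H-chromene-4,7-dione (6‑unsubstituted o‑quinone methide) | C=C1C(=O)C=C(O)C2=C1OC=C(c3ccc(O)cc3O)C2=O
F5 | step 3 | 3-(2,4-dihydroxyphenyl)-5,7-dihydroxy-8-(3-methyl-2-oxobut-3-en-1-yl)-4H-chromen-4-one (des‑prenyl enone) | C=C(C)C(=O)Cc1c(O)cc(O)c2c(=O)c(-c3ccc(O)cc3O)coc12
F6 | step 3 | 3-[2,4-bis(trimethylsilyloxy)phenyl]-8-(3-methyl-2-oxobut-3-en-1-yl)-5,7-bis(trimethylsilyloxy)-4H-chromen-4-one (des‑prenyl tetra‑TMS ketone) | C=C(C)C(=O)Cc1c(O[Si](C)(C)C)cc(O[Si](C)(C)C)c2c(=O)c(-c3ccc(O[Si](C)(C)C)cc3O[Si](C)(C)C)coc12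
F7 | step 3 | 3-[2,4-bis(trimethylsilyloxy)phenyl]-8-[(2R)-2-hydroxy-3-methylbut-3-en-1-yl]-5,7-bis(trimethylsilyloxy)-4H-chromen-4-one (des‑prenyl tetra‑TMS alcohol) | C=C(C)[C@H](O)Cc1c(O[Si](C)(C)C)cc(O[Si](C)(C)C)c2c(=O)c(-c3ccc(O[Si](C)(C)C)cc3O[Si](C)(C)C)coc12
F8 | step 3 | 3-(2,4-dihydroxyphenyl)-5,7-dihydroxy-8-[(2R)-2-hydroxy-3-methylbut-3-en-1-yl]-4H-chromen-4-one (des‑prenyl (R)‑alcohol) | C=C(C)[C@H](O)Cc1c(O)cc(O)c2c(=O)c(-c3ccc(O)cc3O)coc12
F9 | step 6 | 3-(2,4-dihydroxyphenyl)-5,7-dihydroxy-8-(2-hydroxy-3-methylbut-3-en-1-yl)-6-(3-methylbut-2-en-1-yl)-4H-chromen-4-one (racemic) | C=C(C)C(O)Cc1c(O)c(CC=C(C)C)c(O)c2c(=O)c(-c3ccc(O)cc3O)coc12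
F10 | step 6 | (2S)-1-[3-(2,4-dihydroxyphenyl)-5,7-dihydroxy-6-(3-methylbut-2-en-1-yl)-4-oxo-4H-chromen-8-yl]-3-methylbut-3-en-2-yl acetate | C=C(C)[C@@H](OC(C)=O)Cc1c(O)c(CC=C(C)C)c(O)c2c(=O)c(-c3ccc(O)cc3O)coc12
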